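4 questions stand on this flask, and one number read from the earlier runs answers the second of them.

| setting | summer | spring | flask |
|---|---|---|---|
| left-handed substrate | 0.20 M | 0.20 M | 0.20 M |
| right-handed substrate | 0.20 M | 0.20 M | 0.20 M |
| solid reagent | 4.2 equiv | 6.6 equiv | 3.00 equiv |
| remark | run made earlier | run made earlier |  |
| time |  |  | 25 min |

| run | time / min | left-handed product / % | left-handed substrate / % |
|---|---|---|---|
| summer | 2.00 | 0.1 | 38.2 |
| summer | 6.00 | 0.1 | 36.5 |
| summer | 10.0 | 1.6 | 35.3 |
| summer | 15.0 | 2.5 | 33.3 |
| summer | 25.0 | 5.5 | 30.6 |
| summer | 30.0 | 7.4 | 29.5 |
| spring | 2.50 | 0.5 | 37.8 |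
| spring | 4.00 | 0 | 37.1 |
| spring | 6.00 | 0.5 | 36.5 |
| spring | 10.0 | 1.2 | 34.7 |
| spring | 20.0 | 4.5 | 32.6 |
| spring | 30.0 | 7.0 | 28.6 |

(each reading ± 0.3 percentage points)

* how much left-handed product the flask holds at 25 min, in percent of the left-handed substrate and right-handed substrate together charged
* how much left-handed substrate the flask holds at 25 min, in percent of the left-handed substrate and right-handed substrate together charged
* how much decomposed reagent the flask holds at 25 min, in percent of the left-handed substrate and right-handed substrate together charged
* concentration of partner at 25 min, in M

- partner is single-handed; left-handed substrate and right-handed substrate are mirror images of each other, charged as a racemate, each of them at the stated concentration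
- solid, in amounts per volume of the solution: solid reagent
- at the start none of the solid reagent is in solution
- the handed part of partner does not stay in what it makes, so the products of the two hands are mirror images too

Read the left-handed substrate column from top to bottom. The charge gave 50.0 %, yet the first summer row already shows 38.2 %, so watch for an early fall that no row catches, and start counting from that row.

Now go to logarithms. In the summer run, log c(left-handed substrate) falls steadily enough from 38.2 % to 29.5 % for one power of ten to take 249 min. The spring rows, 37.8 % to 28.6 %, give 227 min. Their mean, 238 min, is the decade time: the minutes per power of ten of fall in the left-handed substrate, read from the first row onward at the pace of these rows.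

The two runs held 4.2 equiv and 6.6 equiv of solid reagent, and I take their difference in decade time as scatter. This flask holds 3.00 equiv, below both, so assume that it keeps the same decade time and watch whether it does.

My own reckoning for 25 min then starts from the first summer row and gives 30.6 %. The summer row at that time, which the reckoning did not use, reads 30.6 %. No column shows decomposed reagent or partner, so expect no help from the rows on those.

The forecast gives 5.6 %, 30.6 %, 11 % and 0.02 M, holding that “the flask should follow the same curves”.

The flask gives 5.73 % of left-handed product, 30.6 % of left-handed substrate, 13.0 % of decomposed reagent and 0.142 M of partner, and the substrate lands on my reckoning.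

    partner + left-handed substrate → left-handed product (k = 0.00100 M⁻¹ s⁻¹)
    partner + right-handed substrate → right-handed product (k = 9.40 × 10⁻⁵ M⁻¹ s⁻¹)
    left-handed substrate ⇌ achiral form (K = 0.620, k = 0.00640 s⁻¹)
    right-handed substrate ⇌ achiral form (K = 0.620, k = 0.00640 s⁻¹)
    solid reagent ⇌ partner, rate k5*(cs5 - [partner]) while solid is left; crystals form when [partner] > cs5 (solubility = 0.150 M, k = 0.00300 s⁻¹)
    achiral form → decomposed reagent (k = 4.20 × 10⁻⁴ s⁻¹)

Now read the same flask later, at 40 min, with every charge held. Counted from the same first summer row, that time is 0.159 of a decade time, so the decade time puts the left-handed substrate at 26.5 %. At that time this flask holds 26.5 %.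

Readings and results stem from a simulated flask on assumed constants; scatter was added.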